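**Plan**

- Retrosynthetic cuts, in order: the C7 benzyl ether; the C1'–C2' bond of ring A'; the CH2–CO bond of the cinnamoylmethyl chain; the flavan C4–pyrone C3 bond; the C2–phenyl bond.
- Enabling feature: ring A' (C1' cinnamoyl, C2' and C6' OH, C3' bonded to flavan C4, C4' OMe, C5' H) is an acylphloroglucinol, a folded tetraketide. It is therefore an isomer of a 3-substituted 4-methoxy-6-(acylmethyl)-2-pyrone whose lactone carbonyl becomes C2' and whose side-chain methylene becomes C1'.
- Forward: ring A is oxygenated and acetylated from 5-methoxyresorcinol, ring C is closed as a chromone, phenyl is added at C2, C4 is joined to C3 of triacetic acid lactone, the chain is acylated, the pyrone is isomerised into ring A', and the benzyl group is removed.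
- Stereochemistry: C2 (R) comes from a ligand-controlled conjugate addition of phenylboronic acid to the chromone. C4 (2,4-trans; R in the target) comes from substrate control in the SN1 coupling, the nucleophile entering anti to the 2-phenyl group.

Key step: step 13

Assumption: (E)-N-methoxy-N-methylcinnamamide (20) is a purchased reagent, and LiN(i-Pr)2 and Mg(OMe)2 are used as commercial solutions.

**Route**

Step 1
Reactants: 1 5-methoxyresorcinol
Product: 2 1-methoxy-3,5-bis(methoxymethoxy)benzene
Conditions: MOMCl (2.5 equiv), i-Pr2NEt, CH2Cl2, 0 °C to rt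
Reagents that add atoms: chloromethyl methyl ether, COCCl
Why: Williamson-type O-alkylation of both phenols installs the two methoxymethyl ethers that serve as ortho-directing groups in step 2.

Step 2
Reactants: 2 1-methoxy-3,5-bis(methoxymethoxy)benzene
Product: 5 4-methoxy-2,6-bis(methoxymethoxy)phenol, via aryllithium 3 (not isolated), via dimethyl arylboronate 4 (not isolated)
Conditions: n-BuLi, THF, 0 °C; B(OMe)3, −78 °C to rt; H2O2, aq NaOH, 0 °C
Reagents that add atoms: hydrogen peroxide, OO
Why: Directed ortho-metalation should occur at the carbon flanked by both OCH2OCH3 groups (cooperative chelation, stronger than that of OMe), and borylation followed by oxidative aryl migration from boron to oxygen converts the C–Li bond into the phenol.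

Step 3
Reactants: 5 4-methoxy-2,6-bis(methoxymethoxy)phenol
Product: 6 2,5-dimethoxy-1,3-bis(methoxymethoxy)benzene
Conditions: MeI, K2CO3, DMF, rt
Reagents that add atoms: iodomethane, CI
Why: Williamson O-methylation of the phenoxide fixes the future C8 methoxy group, and the acetal protecting groups are inert to base.

Step 4
Reactants: 6 2,5-dimethoxy-1,3-bis(methoxymethoxy)benzene
Product: 7 2,5-dimethoxybenzene-1,3-diol
Conditions: HCl (cat.), MeOH, 40 °C, argon
Reagents that add atoms: none
Why: Acid-catalysed acetal exchange with methanol removes both methoxymethyl groups as dimethoxymethane and leaves the aryl methyl ethers intact; the air-sensitive diol is used at once.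

Step 5
Reactants: 7 2,5-dimethoxybenzene-1,3-diol
Product: 9 1-(2,4-dihydroxy-3,6-dimethoxyphenyl)ethan-1-one, via ketiminium chloride 8 (not isolated)
Conditions: MeCN, ZnCl2, HCl (g), Et2O, 0 °C; then H2O, 90 °C
Reagents that add atoms: acetonitrile, CC#N; water, O
Why: Houben–Hoesch acylation, in which the two free ring positions are equivalent by symmetry and strongly activated, and the ketiminium salt deactivates the ring towards a second acylation, so a single mono-acetyl product is expected.

Step 6
Reactants: 9 1-(2,4-dihydroxy-3,6-dimethoxyphenyl)ethan-1-one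
Product: 10 1-[4-(benzyloxy)-2-hydroxy-3,6-dimethoxyphenyl]ethan-1-one
Conditions: BnBr (1.05 equiv), K2CO3, acetone, reflux
Reagents that add atoms: benzyl bromide, BrCc1ccccc1
Why: Williamson etherification should be selective for the 4-OH, because the 2-OH is hydrogen-bonded to the ketone and is the less acidic and less nucleophilic of the two.

Step 7
Reactants: 10 1-[4-(benzyloxy)-2-hydroxy-3,6-dimethoxyphenyl]ethan-1-one
Product: 12 7-(benzyloxy)-5,8-dimethoxy-4H-chromen-4-one, via enaminone 11 (not isolated)
Conditions: Me2NCH(OMe)2, toluene, 100 °C; concentrate; conc. HCl, CH2Cl2, rt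
Reagents that add atoms: N,N-dimethylformamide dimethyl acetal, COC(OC)N(C)C
Why: Enaminone route to chromones, in which condensation of the methyl ketone with the amide acetal is followed by acid-promoted addition of the phenol and loss of dimethylamine to close ring C.

Step 8
Reactants: 12 7-(benzyloxy)-5,8-dimethoxy-4H-chromen-4-one, 13 phenylboronic acid
Product: 14 (2R)-7-(benzyloxy)-5,8-dimethoxy-2-phenylchroman-4-one
Conditions: Pd(OCOCF3)2 (10 mol %), (S)-4-tert-butyl-2-(pyridin-2-yl)-4,5-dihydrooxazole (12 mol %), NH4PF6, H2O, ClCH2CH2Cl, 60 °C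
Reagents that add atoms: none
Why: Asymmetric conjugate addition of an arylboronic acid to a chromone at a cationic divalent palladium pyridine-oxazoline complex (transmetalation, insertion of C2=C3 into Pd–Ph, protonolysis), in which the tert-butyl group of the ligand selects the enone face; the (S)-ligand is expected to give 2R by analogy with cyclic enones, and the (R)-ligand is used if the sense proves opposite.

Step 9
Reactants: 14 (2R)-7-(benzyloxy)-5,8-dimethoxy-2-phenylchroman-4-one
Product: 15 (2R,4R)-7-(benzyloxy)-5,8-dimethoxy-2-phenylchroman-4-ol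
Conditions: NaBH4, MeOH–THF, 0 °C
Reagents that add atoms: none
Why: Hydride reduction of the ketone should give mainly the 2,4-cis alcohol at a temperature where the flavanone does not ring-open, and the C4 configuration is immaterial because C4 is ionised in step 10.

Step 10
Reactants: 15 (2R,4R)-7-(benzyloxy)-5,8-dimethoxy-2-phenylchroman-4-ol, 16 triacetic acid lactone (3 equiv)
Product: 18 3-[(2R,4S)-7-(benzyloxy)-5,8-dimethoxy-2-phenylchroman-4-yl]-4-hydroxy-6-methyl-2H-pyran-2-one (2,4-trans), via flavan-4-yl cation 17 (not isolated)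
Conditions: TsOH·H2O (10 mol %), MeCN, 40 °C
Reagents that add atoms: none
Why: Acid-catalysed SN1 (Friedel–Crafts-type) alkylation of the vinylogous acid at C3 by the benzylic cation formed from 15 by loss of water and stabilised by the 5-OMe and 7-OBn groups, in which the nucleophile should enter pseudo-axially anti to the equatorial 2-phenyl group and the peri 5-OMe disfavours a pseudo-equatorial C4 substituent, so the 2,4-trans isomer is expected to predominate (any cis isomer is removed by chromatography); the excess lactone suppresses self-condensation of the flavan.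

Step 11
Reactants: 18 3-[(2R,4S)-7-(benzyloxy)-5,8-dimethoxy-2-phenylchroman-4-yl]-4-hydroxy-6-methyl-2H-pyran-2-one
Product: 19 3-[(2R,4S)-7-(benzyloxy)-5,8-dimethoxy-2-phenylchroman-4-yl]-4-methoxy-6-methyl-2H-pyran-2-one
Conditions: Me2SO4, K2CO3, acetone, reflux
Reagents that add atoms: dimethyl sulfate, COS(=O)(=O)OC
Why: O-Methylation of a 4-hydroxy-2-pyrone under carbonate conditions, which for triacetic acid lactones favours the 4-methoxy-2-pyrone over the 2-methoxy-4-pyranone isomer (the latter, if formed, is separated).

Step 12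
Reactants: 19 3-[(2R,4S)-7-(benzyloxy)-5,8-dimethoxy-2-phenylchroman-4-yl]-4-methoxy-6-methyl-2H-pyran-2-one, 20 (E)-N-methoxy-N-methylcinnamamide
Product: 23 3-[(2R,4S)-7-(benzyloxy)-5,8-dimethoxy-2-phenylchroman-4-yl]-4-methoxy-6-[(3E)-2-oxo-4-phenylbut-3-en-1-yl]-2H-pyran-2-one, via lithiated pyrone 21 (not isolated), via tetrahedral adduct 22 (not isolated)
Conditions: LiN(i-Pr)2 (1.1 equiv), THF, −78 °C; 20 (1.3 equiv), −78 to −40 °C; AcOH, −40 °C, then H2O
Reagents that add atoms: none
Why: Weinreb ketone synthesis on the extended enolate formed by kinetic deprotonation of the C6 methyl group (vinylogous to the lactone carbonyl), in which lithium chelation directs 1,2-addition and the tetrahedral adduct masks the ketone until the quench, so that neither over-addition nor proton transfer from the acidic product should interfere.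

Step 13
Reactants: 23 3-[(2R,4S)-7-(benzyloxy)-5,8-dimethoxy-2-phenylchroman-4-yl]-4-methoxy-6-[(3E)-2-oxo-4-phenylbut-3-en-1-yl]-2H-pyran-2-one
Product: 25 7-O-benzyl derivative of the target, via ring-opened methyl ester 24 (not isolated)
Conditions: Mg(OMe)2 (8 equiv), MeOH, reflux, argon; then cold 1 M HCl to pH 4, 0 °C
Reagents that add atoms: none
Why: Methoxide adds to the lactone carbonyl C2 of the pyrone and opens the ring to methyl ester 24, in which the tetrasubstituted C3=C4 enol ether holds the ester and the C5 methylene cis; the central carbon of the magnesium-chelated 1,3-diketone then attacks the ester carbonyl, methoxide leaves, and enolisation aromatises ring A' with the cinnamoyl group at C1', free hydroxyls at C2' and C6' and the methyl ether at C4'. The closest known reaction is the magnesium methoxide recyclisation of 4-oxygenated 6-(2-oxoalkyl)-2-pyrones (tetraketide lactones) to acylphloroglucinols, an intramolecular Claisen (Dieckmann-type) condensation. Ring A' closes in the 6-exo-trig mode (6-enolendo-exo-trig) by forming the C1'–C2' bond. No stereocentre is created, and C2 and C4 of the flavan carry no acidic hydrogen under alkoxide conditions and pass through unchanged. The step needs C-acylation at C1' in preference to the aldol mode, to conjugate addition of methoxide to the styryl ketone and to relactonisation: the aldol mode is closed because C3' is a fully substituted enol-ether carbon that cannot act as a nucleophile, the other two paths are reversible, and magnesium chelation of the diketone (which also protects it from retro-Claisen cleavage) together with irreversible aromatisation should drain the equilibria towards the chalcone. The cold, weakly acidic quench releases the product from its magnesium phenolate without closing the 2',6'-dihydroxychalcone to a flavanone.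

Step 14
Reactants: 25 7-O-benzyl derivative of the target
Product: 26 target
Conditions: BCl3 (3 equiv), pentamethylbenzene (5 equiv), CH2Cl2, −78 °C; MeOH–CHCl3 quench at −78 °C
Reagents that add atoms: none
Why: Lewis-acid debenzylation with a non-basic cation scavenger, in which BCl3 activates the benzyl ether and the benzyl cation is captured by pentamethylbenzene in a Friedel–Crafts reaction, at a temperature where the three aryl methyl ethers, the enone and both stereocentres should be left untouched.

**Compound list**

1 | 5-methoxyresorcinol (5-methoxybenzene-1,3-diol) | COc1cc(O)cc(O)c1 | starting material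
2 | 1-methoxy-3,5-bis(methoxymethoxy)benzene | COCOc1cc(OC)cc(OCOC)c1 | intermediate
3 | [4-methoxy-2,6-bis(methoxymethoxy)phenyl]lithium (not isolated) | [Li]c1c(OCOC)cc(OC)cc1OCOC | intermediate
4 | dimethyl [4-methoxy-2,6-bis(methoxymethoxy)phenyl]boronate (not isolated) | COB(OC)c1c(OCOC)cc(OC)cc1OCOC | intermediate
5 | 4-methoxy-2,6-bis(methoxymethoxy)phenol | COCOc1cc(OC)cc(OCOC)c1O | intermediate
6 | 2,5-dimethoxy-1,3-bis(methoxymethoxy)benzene | COCOc1cc(OC)cc(OCOC)c1OC | intermediate
7 | 2,5-dimethoxybenzene-1,3-diol | COc1cc(O)c(OC)c(O)c1 | intermediate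
8 | 1-(2,4-dihydroxy-3,6-dimethoxyphenyl)ethan-1-iminium chloride (not isolated) | CC(=[NH2+])c1c(O)c(OC)c(O)cc1OC.[Cl-] | intermediate
9 | 1-(2,4-dihydroxy-3,6-dimethoxyphenyl)ethan-1-one | CC(=O)c1c(O)c(OC)c(O)cc1OC | intermediate
10 | 1-[4-(benzyloxy)-2-hydroxy-3,6-dimethoxyphenyl]ethan-1-one | CC(=O)c1c(O)c(OC)c(OCc2ccccc2)cc1OC | intermediate
11 | (2E)-1-[4-(benzyloxy)-2-hydroxy-3,6-dimethoxyphenyl]-3-(dimethylamino)prop-2-en-1-one (not isolated) | CN(C)/C=C/C(=O)c1c(O)c(OC)c(OCc2ccccc2)cc1OC | intermediate
12 | 7-(benzyloxy)-5,8-dimethoxy-4H-chromen-4-one | O=c1ccoc2c(OC)c(OCc3ccccc3)cc(OC)c12 | intermediate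
13 | phenylboronic acid | OB(O)c1ccccc1 | starting material
14 | (2R)-7-(benzyloxy)-5,8-dimethoxy-2-phenylchroman-4-one | O=C1C[C@H](c2ccccc2)Oc2c(OC)c(OCc3ccccc3)cc(OC)c21 | intermediate
15 | (2R,4R)-7-(benzyloxy)-5,8-dimethoxy-2-phenylchroman-4-ol (2,4-cis) | O[C@@H]1C[C@H](c2ccccc2)Oc2c(OC)c(OCc3ccccc3)cc(OC)c21 | intermediate
16 | triacetic acid lactone (4-hydroxy-6-methyl-2H-pyran-2-one) | Cc1cc(O)cc(=O)o1 | starting material
17 | (2R)-7-(benzyloxy)-5,8-dimethoxy-2-phenylchroman-4-ylium (not isolated) | [CH+]1C[C@H](c2ccccc2)Oc2c(OC)c(OCc3ccccc3)cc(OC)c21 | intermediate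
18 | 3-[(2R,4S)-7-(benzyloxy)-5,8-dimethoxy-2-phenylchroman-4-yl]-4-hydroxy-6-methyl-2H-pyran-2-one (2,4-trans) | Oc1cc(C)oc(=O)c1[C@H]1C[C@H](c2ccccc2)Oc2c(OC)c(OCc3ccccc3)cc(OC)c21 | intermediate
19 | 3-[(2R,4S)-7-(benzyloxy)-5,8-dimethoxy-2-phenylchroman-4-yl]-4-methoxy-6-methyl-2H-pyran-2-one | COc1cc(C)oc(=O)c1[C@H]1C[C@H](c2ccccc2)Oc2c(OC)c(OCc3ccccc3)cc(OC)c21 | intermediate
20 | (2E)-N-methoxy-N-methyl-3-phenylprop-2-enamide (N-methoxy-N-methylcinnamamide) | CON(C)C(=O)/C=C/c1ccccc1 | starting material
21 | 6-(lithiomethyl) derivative of 19 (extended lithium enolate, not isolated) | COc1cc(C[Li])oc(=O)c1[C@H]1C[C@H](c2ccccc2)Oc2c(OC)c(OCc3ccccc3)cc(OC)c21 | intermediate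
22 | lithium alkoxide adduct of 21 to 20 (both epimers at the new carbon, not isolated) | COc1cc(CC(O[Li])(/C=C/c2ccccc2)N(C)OC)oc(=O)c1[C@H]1C[C@H](c2ccccc2)Oc2c(OC)c(OCc3ccccc3)cc(OC)c21 | intermediate
23 | 3-[(2R,4S)-7-(benzyloxy)-5,8-dimethoxy-2-phenylchroman-4-yl]-4-methoxy-6-[(3E)-2-oxo-4-phenylbut-3-en-1-yl]-2H-pyran-2-one | COc1cc(CC(=O)/C=C/c2ccccc2)oc(=O)c1[C@H]1C[C@H](c2ccccc2)Oc2c(OC)c(OCc3ccccc3)cc(OC)c21 | intermediate
24 | methyl (2E,8E)-2-[(2R,4S)-7-(benzyloxy)-5,8-dimethoxy-2-phenylchroman-4-yl]-3-methoxy-5,7-dioxo-9-phenylnona-2,8-dienoate (ester cis to the C4 methylene; present as its magnesium enolate, not isolated) | COC(=O)/C(=C(/OC)CC(=O)CC(=O)/C=C/c1ccccc1)[C@H]1C[C@H](c2ccccc2)Oc2c(OC)c(OCc3ccccc3)cc(OC)c21 | intermediate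
25 | (2E)-1-{3-[(2R,4R)-7-(benzyloxy)-5,8-dimethoxy-2-phenylchroman-4-yl]-2,6-dihydroxy-4-methoxyphenyl}-3-phenylprop-2-en-1-one | COc1cc(O)c(C(=O)/C=C/c2ccccc2)c(O)c1[C@H]1C[C@H](c2ccccc2)Oc2c(OC)c(OCc3ccccc3)cc(OC)c21 | intermediate
26 | (2E)-1-{2,6-dihydroxy-3-[(2R,4R)-7-hydroxy-5,8-dimethoxy-2-phenylchroman-4-yl]-4-methoxyphenyl}-3-phenylprop-2-en-1-one | COc1cc(O)c(C(=O)/C=C/c2ccccc2)c(O)c1[C@H]1C[C@H](c2ccccc2)Oc2c(OC)c(O)cc(OC)c21 | target

**Count**

Total steps: 14. Longest linear sequence: 14 steps (1 to 26); compounds 13, 16 and 20 enter as purchased partners.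

**Steps most likely to fail**

Step 13. Methoxide may cleave the cinnamoyl diketone (retro-Claisen), or methoxide or the diketone enol oxygen may add to the styryl ketone, faster than the lactone carbonyl, which is shielded by the flavanyl group, is opened. The fallback takes the enone out of the recyclisation. Setting out from 19, the lithiated methyl group is acylated with N-methoxy-N-methylacetamide to give the 6-(2-oxopropyl)pyrone F1. Mg(OMe)2 in methanol then performs the same pyrone-to-benzene Claisen closure on a saturated diketone and should give the acetophenone F2. Claisen–Schmidt condensation of F2 with benzaldehyde (KOH, EtOH, rt) installs the styryl group, and the route is rejoined at 25.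

Step 12. The soft extended enolate may add in conjugate fashion to the cinnamoyl acceptor, or the adduct may collapse before the quench so that the acidic ketone protonates unreacted enolate and conversion stalls. The fallback replaces acylation by aldol addition and oxidation. Setting out from 19, the same lithiated species adds 1,2 to cinnamaldehyde at −78 °C to give the allylic alcohol F3 (both carbinol epimers), and Dess–Martin periodinane (NaHCO3, CH2Cl2) oxidises it to the ketone, rejoining the route at 23.

Step 8. Insertion into the electron-rich, doubly alkoxy-donated chromone may be so slow that protodeboronation and biphenyl formation consume the boronic acid, or the facial selectivity may be insufficient. The fallback builds the flavanone as a racemate and resolves it by reduction. Setting out from 10, Claisen–Schmidt condensation with benzaldehyde (KOH, EtOH) gives the 2'-hydroxychalcone F4, and NaOAc in refluxing EtOH closes it to the racemic flavanone F5. Asymmetric transfer hydrogenation under kinetic-resolution conditions with RuCl(p-cymene)[(R,R)-TsDPEN] (TsDPEN = N-tosyl-1,2-diphenylethane-1,2-diamine) and HCO2H–Et3N should reduce only the 2R ketone to the cis alcohol and leave the 2S ketone; the catalyst enantiomer is the one that delivers the 4R carbinol. The route is rejoined at 15.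

Further compounds
F1 | step 13 | 3-[(2R,4S)-7-(benzyloxy)-5,8-dimethoxy-2-phenylchroman-4-yl]-4-methoxy-6-(2-oxopropyl)-2H-pyran-2-one | COc1cc(CC(C)=O)oc(=O)c1[C@H]1C[C@H](c2ccccc2)Oc2c(OC)c(OCc3ccccc3)cc(OC)c21
F2 | step 13 | 1-{3-[(2R,4R)-7-(benzyloxy)-5,8-dimethoxy-2-phenylchroman-4-yl]-2,6-dihydroxy-4-methoxyphenyl}ethan-1-one | COc1cc(O)c(C(C)=O)c(O)c1[C@H]1C[C@H](c2ccccc2)Oc2c(OC)c(OCc3ccccc3)cc(OC)c21
F3 | step 12 | 3-[(2R,4S)-7-(benzyloxy)-5,8-dimethoxy-2-phenylchroman-4-yl]-6-[(3E)-2-hydroxy-4-phenylbut-3-en-1-yl]-4-methoxy-2H-pyran-2-one (both carbinol epimers) | COc1cc(CC(O)/C=C/c2ccccc2)oc(=O)c1[C@H]1C[C@H](c2ccccc2)Oc2c(OC)c(OCc3ccccc3)cc(OC)c21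
F4 | step 8 | (2E)-1-[4-(benzyloxy)-2-hydroxy-3,6-dimethoxyphenyl]-3-phenylprop-2-en-1-one | COc1cc(OCc2ccccc2)c(OC)c(O)c1C(=O)/C=C/c1ccccc1
F5 | step 8 | racemic 7-(benzyloxy)-5,8-dimethoxy-2-phenylchroman-4-one | O=C1CC(c2ccccc2)Oc2c(OC)c(OCc3ccccc3)cc(OC)c21
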